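**Strategy.** The target is a chalcan–flavan dimer: C8 of ring A of an epigallocatechin gallate unit carries the benzylic carbon of a ring-opened second unit. Both halves are cut back to one enantiopure erythro 1-aryl-2,3-epoxypropan-1-ol. In the key step this epoxy alcohol acts as a 1,3-dielectrophile towards a symmetric phloroglucinol diether: the phenol oxygen (O1) displaces the benzylic hydroxyl with inversion (C2), then the neighbouring ring-A carbon (C4a) opens the epoxide terminus (C4), so ring C and its cis-2,3 stereocentres arise in one flask. It exploits the adjacent O1/C4a nucleophilic pair of ring A and the C3 oxygen flanked by electrophilic C2 and C4. The same epoxy alcohol, opened by a phloroglucinyl Grignard reagent, becomes the chalcan electrophile.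

Key step: step 3

Remark: the configurations are read from the SMILES as (2R,3R) in the flavan and (1S,2R) in the open chain; compounds 1, 2, 5, 8 and 16 are taken as purchasable, and benzyl is the only protecting group.

Step 1
Reactants: 1 3,4,5-tris(benzyloxy)benzaldehyde; 2 vinylmagnesium bromide
Product: 3 rac-1-[3,4,5-tris(benzyloxy)phenyl]prop-2-en-1-ol
Conditions: THF, −20 → 0 °C; aqueous work-up
Reagents that add atoms: none
Why: Grignard 1,2-addition to a non-enolisable aldehyde should give the aryl vinyl carbinol as a racemate, which is resolved in step 2.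

Step 2
Reactants: 3 rac-1-[3,4,5-tris(benzyloxy)phenyl]prop-2-en-1-ol
Product: 4 (S)-[(2R)-oxiran-2-yl][3,4,5-tris(benzyloxy)phenyl]methanol (erythro)
Conditions: Ti(OiPr)4 (10 mol %), L-(+)-diisopropyl tartrate (12 mol %), t-BuOOH (0.45 equiv), 4 Å MS, CH2Cl2, −20 °C
Reagents that add atoms: tert-butyl hydroperoxide, CC(C)(C)OO
Why: Sharpless kinetic resolution: with the L-(+)-tartrate the (R)-carbinol should be epoxidised much faster than its antipode and on the alkene face that gives the erythro product, so the tartrate sets the (S)-carbinol/(R)-oxirane pair of 4 while the (S)-alcohol stays behind.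

Step 3
Reactants: 4 (S)-[(2R)-oxiran-2-yl][3,4,5-tris(benzyloxy)phenyl]methanol; 5 3,5-bis(benzyloxy)phenol
Product: 7 (2R,3R)-5,7-bis(benzyloxy)-2-[3,4,5-tris(benzyloxy)phenyl]chroman-3-ol, via aryl epoxy ether 6 (not isolated)
Conditions: PPh3 (1.2 equiv), DIAD (1.3 equiv), toluene, 0 °C → rt; then CH2Cl2, AuCl3 (5 mol %), AgOTf (15 mol %), 0 °C → rt
Reagents that add atoms: none
Why: Under Mitsunobu conditions the benzylic hydroxyl of 4 becomes an alkoxyphosphonium leaving group that the phenoxide of 5 displaces through oxygen in an SN2 step (O1–C2 bond, ether 6); the gold Lewis acid added to the same flask then activates the terminal epoxide, and the ring-A carbon ortho to the new ether oxygen attacks its CH2 terminus in a Friedel–Crafts cycloalkylation (C4–C4a bond), the epoxide oxygen becoming the C3 hydroxyl. The closest known reaction types are the Mitsunobu etherification of phenols with secondary benzylic alcohols and the AuCl3/AgOTf-catalysed epoxy-arene cyclisation of aryl ethers of this kind, telescoped here into a formal [3+3] annulation. Ring C, the only ring formed, closes by 6-endo-tet opening of the epoxide by the arene. C2 is set by SN2 inversion of the (S)-carbinol carbon of 4, and C3 is the (R)-oxirane carbon of 4, whose C–O bond is never broken, so the erythro epoxy alcohol maps onto the 2,3-cis (2R,3R) flavan. The step needs O- over C-alkylation and inversion over ionisation at C2, which the neutral ion-pair mechanism in toluene and the two meta benzyloxy groups of ring B (they attenuate benzylic cation formation) should secure, and it needs 6-endo over 5-exo attack, which the unhindered primary terminus and the inductively deactivated internal carbon should secure. Site selectivity on ring A needs no control, because the two positions ortho to the hydroxyl of symmetric 5 are equivalent and the para position cannot reach the epoxide.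

Step 4
Reactants: 8 1,3,5-tris(benzyloxy)benzene
Product: 9 2-bromo-1,3,5-tris(benzyloxy)benzene
Conditions: NBS (1.0 equiv), CH2Cl2, −20 → 0 °C
Reagents that add atoms: N-bromosuccinimide, O=C1CCC(=O)N1Br
Why: Electrophilic aromatic bromination of the symmetric, strongly activated triether should stop after one substitution with one equivalent of NBS, all three free positions being equivalent.

Step 5
Reactants: 9 2-bromo-1,3,5-tris(benzyloxy)benzene (2.2 equiv); 4 (S)-[(2R)-oxiran-2-yl][3,4,5-tris(benzyloxy)phenyl]methanol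
Product: 11 (1S,2R)-1-[3,4,5-tris(benzyloxy)phenyl]-3-[2,4,6-tris(benzyloxy)phenyl]propane-1,2-diol, via aryl Grignard reagent 10 (not isolated)
Conditions: 9, Mg, THF, 50 °C; then 4, CuI (10 mol %), THF, −30 → 0 °C; aqueous work-up
Reagents that add atoms: none
Why: Copper-catalysed Grignard opening of the terminal epoxide should occur at the unhindered CH2 carbon (SN2) and leave both stereocentres of 4 untouched; the first equivalent of 10 only deprotonates the hydroxyl, and the covalent magnesium alkoxide should not undergo Payne rearrangement at this temperature.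

Step 6
Reactants: 11 (1S,2R)-1-[3,4,5-tris(benzyloxy)phenyl]-3-[2,4,6-tris(benzyloxy)phenyl]propane-1,2-diol
Product: 14 (2S,3R)-2-[3,4,5-tris(benzyloxy)phenyl]-3-[2,4,6-tris(benzyloxy)benzyl]oxirane (cis), via cyclic orthoacetate 12 (not isolated), via chloro acetate 13 (not isolated)
Conditions: MeC(OMe)3, PPTS (cat.), CH2Cl2, rt; then Me3SiCl, 0 °C; then K2CO3, MeOH, 0 °C → rt
Reagents that add atoms: none
Why: Orthoester-mediated diol-to-epoxide conversion: chloride opens the acetoxonium ion at the benzylic carbon with inversion and the alkoxide freed by methanolysis displaces chloride with a second inversion, so the erythro diol should give the cis epoxide with both configurations retained.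

Step 7
Reactants: 14 (2S,3R)-2-[3,4,5-tris(benzyloxy)phenyl]-3-[2,4,6-tris(benzyloxy)benzyl]oxirane; 7 (2R,3R)-5,7-bis(benzyloxy)-2-[3,4,5-tris(benzyloxy)phenyl]chroman-3-ol
Product: 15 (2R,3R)-5,7-bis(benzyloxy)-8-{(1S,2R)-2-hydroxy-1-[3,4,5-tris(benzyloxy)phenyl]-3-[2,4,6-tris(benzyloxy)phenyl]propyl}-2-[3,4,5-tris(benzyloxy)phenyl]chroman-3-ol
Conditions: equimolar amounts, 14 added slowly to 7 in CF3CH2OH/CH2Cl2 (3:1), 0 °C → rt
Reagents that add atoms: none
Why: Friedel–Crafts alkylation by SN2-type opening of an aryl epoxide with an electron-rich arene in a fluorinated alcohol is a pure addition that should invert the benzylic carbon of the cis epoxide and so set the (S) diarylmethine centre, the arene reacting at C8 (flanked by the pyran oxygen and one benzyloxy group, the usual site of electrophilic substitution in 5,7-di-O-benzyl flavan-3-ols) while C6 and the free positions of the 2,4,6-tribenzyloxyphenyl ring are each shielded by two benzyloxy groups, and slow addition of the epoxide keeps the arene in excess over unreacted electrophile.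

Step 8
Reactants: 15 the diol from step 7; 16 3,4,5-tris(benzyloxy)benzoic acid (2.5 equiv)
Product: 17 bis[3,4,5-tris(benzyloxy)benzoate] of 15 (esters at the chroman C3 oxygen and at the open-chain C2 oxygen; heptadeca-O-benzyl derivative of the target)
Conditions: DCC, DMAP, CH2Cl2, rt
Reagents that add atoms: none
Why: Steglich esterification should acylate the two secondary hydroxyls, the only free OH groups left, without touching any stereocentre.

Step 9
Reactants: 17 the heptadeca-O-benzyl bis-gallate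
Product: 18 (2R,3R)-5,7-dihydroxy-8-[(1S,2R)-2-(3,4,5-trihydroxybenzoyloxy)-1-(3,4,5-trihydroxyphenyl)-3-(2,4,6-trihydroxyphenyl)propyl]-2-(3,4,5-trihydroxyphenyl)chroman-3-yl 3,4,5-trihydroxybenzoate (CNP0155034.1)
Conditions: H2 (1 atm), Pd(OH)2/C, THF/MeOH, rt
Reagents that add atoms: none
Why: Catalytic hydrogenolysis should cleave all seventeen benzyl ethers under neutral conditions, while the esters, the cyclic C2–O1 ether bond and the stereocentres are expected to survive as in debenzylations of benzylated catechin gallates.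

**Compound list**

1 | 3,4,5-tris(benzyloxy)benzaldehyde | O=Cc1cc(OCc2ccccc2)c(OCc2ccccc2)c(OCc2ccccc2)c1 | starting material
2 | vinylmagnesium bromide | C=C[Mg]Br | starting material
3 | rac-1-[3,4,5-tris(benzyloxy)phenyl]prop-2-en-1-ol | C=CC(O)c1cc(OCc2ccccc2)c(OCc2ccccc2)c(OCc2ccccc2)c1 | intermediate
4 | (S)-[(2R)-oxiran-2-yl][3,4,5-tris(benzyloxy)phenyl]methanol (erythro) | O[C@@H](c1cc(OCc2ccccc2)c(OCc2ccccc2)c(OCc2ccccc2)c1)[C@H]1CO1 | intermediate
5 | 3,5-bis(benzyloxy)phenol | Oc1cc(OCc2ccccc2)cc(OCc2ccccc2)c1 | starting material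
6 | (2R)-2-{(R)-[3,5-bis(benzyloxy)phenoxy][3,4,5-tris(benzyloxy)phenyl]methyl}oxirane | c1ccccc1COc1cc(OCc2ccccc2)cc(O[C@H](c2cc(OCc3ccccc3)c(OCc3ccccc3)c(OCc3ccccc3)c2)[C@H]2CO2)c1 | intermediate (not isolated)
7 | (2R,3R)-5,7-bis(benzyloxy)-2-[3,4,5-tris(benzyloxy)phenyl]chroman-3-ol (penta-O-benzyl epigallocatechin) | O[C@@H]1Cc2c(OCc3ccccc3)cc(OCc3ccccc3)cc2O[C@@H]1c1cc(OCc2ccccc2)c(OCc2ccccc2)c(OCc2ccccc2)c1 | intermediate
8 | 1,3,5-tris(benzyloxy)benzene | c1(OCc2ccccc2)cc(OCc2ccccc2)cc(OCc2ccccc2)c1 | starting material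
9 | 2-bromo-1,3,5-tris(benzyloxy)benzene | Brc1c(OCc2ccccc2)cc(OCc2ccccc2)cc1OCc1ccccc1 | intermediate
10 | [2,4,6-tris(benzyloxy)phenyl]magnesium bromide | Br[Mg]c1c(OCc2ccccc2)cc(OCc2ccccc2)cc1OCc1ccccc1 | intermediate (not isolated)
11 | (1S,2R)-1-[3,4,5-tris(benzyloxy)phenyl]-3-[2,4,6-tris(benzyloxy)phenyl]propane-1,2-diol (erythro) | O[C@@H](c1cc(OCc2ccccc2)c(OCc2ccccc2)c(OCc2ccccc2)c1)[C@H](O)Cc1c(OCc2ccccc2)cc(OCc2ccccc2)cc1OCc1ccccc1 | intermediate
12 | (4S,5R)-2-methoxy-2-methyl-4-[3,4,5-tris(benzyloxy)phenyl]-5-[2,4,6-tris(benzyloxy)benzyl]-1,3-dioxolane (cis; mixture at the orthoester carbon) | COC1(C)O[C@@H](c2cc(OCc3ccccc3)c(OCc3ccccc3)c(OCc3ccccc3)c2)[C@@H](Cc2c(OCc3ccccc3)cc(OCc3ccccc3)cc2OCc2ccccc2)O1 | intermediate (not isolated)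
13 | (1R,2R)-1-chloro-1-[3,4,5-tris(benzyloxy)phenyl]-3-[2,4,6-tris(benzyloxy)phenyl]propan-2-yl acetate | Cl[C@H](c1cc(OCc2ccccc2)c(OCc2ccccc2)c(OCc2ccccc2)c1)[C@H](OC(C)=O)Cc1c(OCc2ccccc2)cc(OCc2ccccc2)cc1OCc1ccccc1 | intermediate (not isolated)
14 | (2S,3R)-2-[3,4,5-tris(benzyloxy)phenyl]-3-[2,4,6-tris(benzyloxy)benzyl]oxirane (cis) | O1[C@@H](c2cc(OCc3ccccc3)c(OCc3ccccc3)c(OCc3ccccc3)c2)[C@H]1Cc1c(OCc2ccccc2)cc(OCc2ccccc2)cc1OCc1ccccc1 | intermediate
15 | (2R,3R)-5,7-bis(benzyloxy)-8-{(1S,2R)-2-hydroxy-1-[3,4,5-tris(benzyloxy)phenyl]-3-[2,4,6-tris(benzyloxy)phenyl]propyl}-2-[3,4,5-tris(benzyloxy)phenyl]chroman-3-ol | O[C@H](Cc1c(OCc3ccccc3)cc(OCc3ccccc3)cc1OCc1ccccc1)[C@@H](c1cc(OCc3ccccc3)c(OCc3ccccc3)c(OCc3ccccc3)c1)c1c(OCc3ccccc3)cc(OCc3ccccc3)c2c1O[C@H](c1cc(OCc3ccccc3)c(OCc3ccccc3)c(OCc3ccccc3)c1)[C@H](O)C2 | intermediate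
16 | 3,4,5-tris(benzyloxy)benzoic acid | OC(=O)c1cc(OCc2ccccc2)c(OCc2ccccc2)c(OCc2ccccc2)c1 | starting material
17 | bis[3,4,5-tris(benzyloxy)benzoate] of 15 (heptadeca-O-benzyl derivative of the target) | O=C(O[C@H](Cc1c(OCc3ccccc3)cc(OCc3ccccc3)cc1OCc1ccccc1)[C@@H](c1cc(OCc3ccccc3)c(OCc3ccccc3)c(OCc3ccccc3)c1)c1c(OCc3ccccc3)cc(OCc3ccccc3)c2c1O[C@H](c1cc(OCc3ccccc3)c(OCc3ccccc3)c(OCc3ccccc3)c1)[C@H](OC(=O)c1cc(OCc3ccccc3)c(OCc3ccccc3)c(OCc3ccccc3)c1)C2)c1cc(OCc2ccccc2)c(OCc2ccccc2)c(OCc2ccccc2)c1 | intermediate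
18 | CNP0155034.1, (2R,3R)-5,7-dihydroxy-8-[(1S,2R)-2-(3,4,5-trihydroxybenzoyloxy)-1-(3,4,5-trihydroxyphenyl)-3-(2,4,6-trihydroxyphenyl)propyl]-2-(3,4,5-trihydroxyphenyl)chroman-3-yl 3,4,5-trihydroxybenzoate | O=C(O[C@H](Cc1c(O)cc(O)cc1O)[C@@H](c1cc(O)c(O)c(O)c1)c1c(O)cc(O)c2c1O[C@H](c1cc(O)c(O)c(O)c1)[C@H](OC(=O)c1cc(O)c(O)c(O)c1)C2)c1cc(O)c(O)c(O)c1 | target

**Step count and risks**

Total step count: 9. Longest linear sequence: 7 steps (1, 2, 5, 6, 7, 8, 9).

Steps most likely to fail:

Step 7. The epoxide may ionise before the arene arrives, so that inversion at the benzylic carbon is lost (cis-to-trans isomerisation, free cation, hydride shift). The arene may also react at C6, an ortho benzyloxy oxygen may capture the cation, or, because the partners are used in equimolar amounts, the electron-rich ring of a second molecule of 14 may compete with 7. The fallback sets out from 7 and returns to the route at 15. Bromination of 7 with NBS (CH2Cl2, −78 °C → rt), which in 5,7-di-O-benzyl flavan-3-ols goes to C8, should give (2R,3R)-8-bromo-5,7-bis(benzyloxy)-2-[3,4,5-tris(benzyloxy)phenyl]chroman-3-ol F1. Deprotonation of the hydroxyl with MeLi and bromine–lithium exchange with t-BuLi (THF, −78 °C) should give the C8-lithiated lithium alkoxide F2. With BF3·OEt2 this aryllithium should open epoxide 14 at the benzylic carbon in a true SN2 step, so that the site is fixed by the former C–Br bond and inversion no longer depends on ion-pair behaviour. Aqueous work-up returns 15.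

Step 3. The benzylic alkoxyphosphonium ion may ionise (loss of inversion, C-alkylation of the phenol), the gold catalyst may be inhibited by the phosphine oxide and hydrazide left in the flask, or the arene may attack 5-exo. The fallback sets out from 1 and 5, returns at 7, and still forms both ring-C bonds in one operation. Aldol condensation of 1 with 2-(benzyloxy)acetaldehyde (pyrrolidine, AcOH) should give (Z)-2-(benzyloxy)-3-[3,4,5-tris(benzyloxy)phenyl]prop-2-enal F3. Heating F3 with 5 and PhB(OH)2/AcOH in toluene should give rac-3,5,7-tris(benzyloxy)-2-[3,4,5-tris(benzyloxy)phenyl]-2H-chromene F4. This proceeds by ortho-selective hydroxyalkylation through the aryl boronate, ortho-quinone methide formation and oxa-6π electrocyclisation. Aqueous HCl in THF should hydrolyse the benzyl enol ether to rac-5,7-bis(benzyloxy)-2-[3,4,5-tris(benzyloxy)phenyl]chroman-3-one F5. Asymmetric transfer hydrogenation with RuCl[(S,S)-TsDPEN](p-cymene) or its antipode (the one that gives the 3R alcohol), HCO2H/Et3N, under dynamic kinetic resolution should return cis-(2R,3R) 7. Here C2 epimerises through the enol and hydride adds anti to the aryl group.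

Step 6. The benzylic carbon may epimerise while it carries chloride, or the chloride may undergo methanolysis in competition with ring closure; either would give the trans epoxide or a methyl ether. The fallback sets out from 11 and returns at 15, bypassing 14. Treatment of 11 with 1,1'-sulfonyldiimidazole and NaH (THF, −20 °C) should give, without any substitution at carbon, the cis cyclic sulfate (4S,5R)-4-[3,4,5-tris(benzyloxy)phenyl]-5-[2,4,6-tris(benzyloxy)benzyl]-1,3,2-dioxathiolane 2,2-dioxide F6. F6 is used directly as the electrophile towards 7 (CH2Cl2/(CF3)2CHOH, 2,6-di-tert-butyl-4-methylpyridine, −30 °C → rt). The tethered sulfate leaves on its own face, so C8 should enter with inversion to give the hydrogen sulfate of 15 at the open-chain oxygen F7. Hydrolysis (cat. H2SO4, H2O, THF) gives 15.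

Further compounds
F1 | step 7 | (2R,3R)-8-bromo-5,7-bis(benzyloxy)-2-[3,4,5-tris(benzyloxy)phenyl]chroman-3-ol | O[C@@H]1Cc2c(OCc3ccccc3)cc(OCc3ccccc3)c(Br)c2O[C@@H]1c1cc(OCc2ccccc2)c(OCc2ccccc2)c(OCc2ccccc2)c1
F2 | step 7 | lithium (2R,3R)-5,7-bis(benzyloxy)-8-lithio-2-[3,4,5-tris(benzyloxy)phenyl]chroman-3-olate | [Li]O[C@@H]1Cc2c(OCc3ccccc3)cc(OCc3ccccc3)c([Li])c2O[C@@H]1c1cc(OCc2ccccc2)c(OCc2ccccc2)c(OCc2ccccc2)c1
F3 | step 3 | (Z)-2-(benzyloxy)-3-[3,4,5-tris(benzyloxy)phenyl]prop-2-enal | O=C/C(OCc1ccccc1)=C/c1cc(OCc2ccccc2)c(OCc2ccccc2)c(OCc2ccccc2)c1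
F4 | step 3 | rac-3,5,7-tris(benzyloxy)-2-[3,4,5-tris(benzyloxy)phenyl]-2H-chromene | C1(OCc2ccccc2)=Cc2c(OCc3ccccc3)cc(OCc3ccccc3)cc2OC1c1cc(OCc2ccccc2)c(OCc2ccccc2)c(OCc2ccccc2)c1
F5 | step 3 | rac-5,7-bis(benzyloxy)-2-[3,4,5-tris(benzyloxy)phenyl]chroman-3-one | O=C1Cc2c(OCc3ccccc3)cc(OCc3ccccc3)cc2OC1c1cc(OCc2ccccc2)c(OCc2ccccc2)c(OCc2ccccc2)c1
F6 | step 6 | (4S,5R)-4-[3,4,5-tris(benzyloxy)phenyl]-5-[2,4,6-tris(benzyloxy)benzyl]-1,3,2-dioxathiolane 2,2-dioxide (cis) | O=S1(=O)O[C@@H](c2cc(OCc3ccccc3)c(OCc3ccccc3)c(OCc3ccccc3)c2)[C@@H](Cc2c(OCc3ccccc3)cc(OCc3ccccc3)cc2OCc2ccccc2)O1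
F7 | step 6 | hydrogen sulfate of 15 at the open-chain C2 oxygen | OS(=O)(=O)O[C@H](Cc1c(OCc3ccccc3)cc(OCc3ccccc3)cc1OCc1ccccc1)[C@@H](c1cc(OCc3ccccc3)c(OCc3ccccc3)c(OCc3ccccc3)c1)c1c(OCc3ccccc3)cc(OCc3ccccc3)c2c1O[C@H](c1cc(OCc3ccccc3)c(OCc3ccccc3)c(OCc3ccccc3)c1)[C@H](O)C2
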